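The runs are simulated with constants of no real substance; noise was put on by code.

- Of every left-handed substrate molecule charged to the midnight run, 16.0% is still unreacted at the last reading, and that survival chance is what I plan with.

in all of them: left-handed substrate 0.32 M; right-handed substrate 0.32 M
- spring: coupling partner 0.43 M; precatalyst 6.4 mM; temperature 5 °C; run made earlier
- midnight: coupling partner 0.96 M; precatalyst 6.4 mM; temperature 38 °C; run made earlier
- autumn: coupling partner 0.64 M; precatalyst 3.2 mM; temperature 5 °C; run made earlier
- north-west: coupling partner 0.640 M; precatalyst 6.4 mM; temperature 50 °C; time 5.0 d
- west: coupling partner 0.640 M; precatalyst 6.4 mM; temperature −10 °C; time 5.0 d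
- east: coupling partner 0.640 M; precatalyst 6.4 mM; temperature 20 °C; time 5.0 d

| run | time / d | left-handed product / % | left-handed substrate / % |
|---|---|---|---|
| spring | 2.50 | 16 | 38 |
| spring | 8.00 | 33 | 17 |
| spring | 12.0 | 34 | 15 |
| spring | 20.0 | 36 | 15 |
| spring | 30.0 | 38 | 10 |
| midnight | 0.417 | 40 | 13 |
| midnight | 0.833 | 41 | 10 |
| midnight | 1.67 | 42 | 6 |
| midnight | 3.00 | 42 | 8 |
| midnight | 5.00 | 44 | 8 |
| autumn | 2.50 | 14 | 39 |
| autumn | 8.00 | 29 | 22 |
| autumn | 12.0 | 37 | 15 |
| autumn | 20.0 | 42 | 7 |
| autumn | 30.0 | 48 | 5 |

(standard deviation of a reading: 2 percentage points)

- free catalyst is single-handed; left-handed substrate and right-handed substrate are mirror images of each other, charged as a racemate, each of them at the stated concentration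
- the numbers in the tables scatter by 2 percentage points (one standard deviation)
- steps under discussion: precatalyst -> free catalyst; coupling partner + free catalyst + right-handed substrate -> free catalyst + right-handed product; free catalyst -> spent catalyst; coupling partner + free catalyst + left-handed substrate -> free catalyst + left-handed product

- the flask with the highest amount of left-handed product, in percent of the left-handed substrate and right-handed substrate together charged ("all alike" if they lie within 1.5 percentage points) (north-west / west / east / all alike)
- final left-handed product, as a percentage of the left-handed substrate and right-handed substrate together charged, in north-west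
- final left-handed product, as a percentage of the left-handed substrate and right-handed substrate together charged, in west
- final left-handed product, as a percentage of the left-handed substrate and right-handed substrate together charged, in east

- My bench rule says rates double every 10 degrees. East and west each lie 15.0 degrees from 5 °C, a factor 2.83.
- So east's 5.0 d counts as 14.2 d at 5 °C. Autumn, with half the precatalyst, reads 37% and 42% around there, so I commit to about 39.5% for east.
- West's 5.0 d counts as 1.77 d, and scaling spring's first reading gives about 11.3% for west.
- The rule breaks at midnight. Time grows 12.0-fold between first and last reading, yet left-handed product gains 4 percentage points, though partner was charged at 1.50 equivalents of both substrates. I read this as free catalyst dying first.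
- Each left-handed molecule therefore faces a fork: it couples, or it outlasts the catalyst. I define the reach ρ as the natural log of charged over final left-handed substrate, treating its loss as pseudo-first-order. Midnight gives ρ = 1.83, a reading with the scatter in it.
- I assume ρ scales with partner and catalyst. Midnight at the new partner charge becomes 1.22. Autumn, still moving, gives 4.61 at full catalyst, which is a floor.
- I draw a straight line of ln ρ against temperature through autumn and midnight. North-west lies 12.0 degrees beyond midnight, so its figure is an extrapolation, unbracketed, on a slope that rests on a floor value: 0.754, so about 26.5% left-handed product. East lies between the two runs and is interpolated at 2.52, an estimate of 46.0% once its catalyst is spent, above my 39.5% for the time asked.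
- The forecast names east, with 25% for north-west, 7% for west (below my figure) and 40% for east, on the ground that “At 50 °C the catalyst dies early”.
- The flasks give 23.6% in north-west, 3.37% in west and 43.7% in east, so east holds most.

    precatalyst → free catalyst (k = 0.110 h⁻¹, Ea = 89.0 kJ mol⁻¹)
    coupling partner + free catalyst + right-handed substrate → free catalyst + right-handed product (k = 11.0 M⁻² h⁻¹, Ea = 64.0 kJ mol⁻¹)
    free catalyst → spent catalyst (k = 0.0110 h⁻¹, Ea = 109 kJ mol⁻¹)
    coupling partner + free catalyst + left-handed substrate → free catalyst + left-handed product (k = 19.0 M⁻² h⁻¹, Ea = 54.0 kJ mol⁻¹)
    (constants at 20 °C)

- North-west has free catalyst at 0% by 2.50 d, with 55% of its partner charge unused. Its 53% of left-handed substrate remaining gives ρ = 0.635, less than midnight's 1.83. East, left ten times as long, has spent catalyst at >99.9% and left-handed substrate at 4.29%, which gives ρ = 2.46.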